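**Retrosynthetic overview**
1. The target is opened last by a zinc-mediated reductive ring opening of a masked ether in which ring B of the honokiol part is tied up as a 2-(iodomethyl)dihydrobenzofuran; this frees the 4'-OH and the 3'-allyl group together.
2. Key disconnection: the C4–O(aryl) bond, made by Markovnikov addition of the only free phenol of masked honokiol across the exocyclic C4=C15 alkene of (+)-β-eudesmol; this sets C4 (aryloxy α, equatorial).
3. Masked honokiol comes from honokiol by 5-exo iodoetherification, which only the ortho-allylphenol ring B can undergo, so the two hydroxyls are told apart by constitution.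
4. Ring order: the decalin (C5, C7, C10 stereocentres) and the biaryl are bought intact; the only ring formed is the temporary dihydrobenzofuran (step 1), opened again in step 3.

Assumption: honokiol and natural (+)-β-eudesmol are taken as inexpensive commercial natural products. The carbon created in step 1 is racemic, so 6 and 7 are 1:1 epimer mixtures at that carbon only, and it is erased in step 3.

**Step 1**
Reactants: 1 honokiol
Product: 2 rac-2-[2-(iodomethyl)-2,3-dihydro-1-benzofuran-5-yl]-4-(prop-2-enyl)phenol
Conditions: I2 (1.1 equiv), NaHCO3 (2 equiv), MeCN, 0 °C, dark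
Reagents that add atoms: iodine, I-I
Why: 5-exo iodoetherification (halocyclisation) is possible only for ring B, whose hydroxyl is ortho to an allyl group, so the 4'-OH and its allyl group are masked together while the 2-OH and the para-allyl group of ring A cannot cyclise; the new carbon is racemic and is removed in step 3.

**Step 2**
Reactants: 2 rac-2-[2-(iodomethyl)-2,3-dihydro-1-benzofuran-5-yl]-4-(prop-2-enyl)phenol (1.0 equiv); 3 (+)-β-eudesmol (1.5 equiv)
Product: 6 2-[(2R,4aR,8R,8aR)-8-({2-[2-(iodomethyl)-2,3-dihydro-1-benzofuran-5-yl]-4-(prop-2-enyl)phenyl}oxy)-4a,8-dimethyldecahydronaphthalen-2-yl]propan-2-ol (1:1 epimers at the dihydrobenzofuran carbon), via eudesman-4-yl radical 4 (not isolated), via eudesman-4-yl cation 5 (not isolated)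
Conditions: Co(C36H54N2O2), the divalent cobalt complex of N,N'-bis(3,5-di-tert-butylsalicylidene)-2,3-dimethylbutane-2,3-diamine (5 mol %), N-fluoro-2,4,6-trimethylpyridinium triflate (2.0 equiv), (HMe2Si)2O (2.0 equiv), PhCF3 (0.3 M), 0 °C to rt
Reagents that add atoms: none
Why: Proposed new method: a cobalt-hydride hydrogen-atom-transfer / radical–polar crossover Markovnikov hydroaryloxylation run with a hindered 2-arylphenol as the limiting, stoichiometric nucleophile at a fully substituted decalin carbon; the N-fluoropyridinium salt oxidises divalent cobalt to a trivalent cobalt fluoride, the disiloxane turns this into a trivalent cobalt hydride, and H• is transferred to the terminal CH2 of the 1,1-disubstituted alkene of 3 to give tertiary radical 4 (the allyl group of 2 would give only a secondary radical and should react at least ten times more slowly; the primary C–I bond and the tertiary alcohol should be inert because no low-valent cobalt and no strong acid are present); 4 is oxidised in the solvent cage by trivalent cobalt to cation-like 5, which the collidine-hydrogen-bonded phenol captures irreversibly at oxygen from the α face, equatorial and anti to the axial C10 methyl group (the face on which this C4 cation is hydrated to cryptomeridiol), so C4 becomes R with the aryloxy group α; closest known reaction type: cobalt salen / N-fluoropyridinium / silane Markovnikov hydroalkoxylation of unactivated alkenes (Mukaiyama-type hydrofunctionalisation), established with simple alcohols in large excess and with intramolecular phenols.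

**Step 3**
Reactants: 6 the masked ether from step 2
Product: 8 2-[(2R,4aR,8R,8aR)-8-{[4'-hydroxy-3',5-di(prop-2-enyl)biphenyl-2-yl]oxy}-4a,8-dimethyldecahydronaphthalen-2-yl]propan-2-ol (target), via alkylzinc iodide 7 (not isolated)
Conditions: Zn dust (activated, 5 equiv), NH4Cl (3 equiv), EtOH/THF 4:1, 60 °C
Reagents that add atoms: none
Why: Zinc inserts into the primary C–I bond to give 7, which expels the β-aryloxide (reductive β-elimination, Boord-type fragmentation); this regenerates the 3'-allyl group and the 4'-phenol under near-neutral conditions that leave the tertiary alkyl aryl ether, the tertiary alcohol and the four stereocentres (C4, C5, C7, C10) untouched, and both epimers of 6 converge on one product.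

**Compound list**
1 | honokiol, 2-(4-hydroxy-3-prop-2-enylphenyl)-4-prop-2-enylphenol | C=CCc1ccc(O)c(-c2ccc(O)c(CC=C)c2)c1 | starting material
2 | rac-2-[2-(iodomethyl)-2,3-dihydro-1-benzofuran-5-yl]-4-(prop-2-enyl)phenol | C=CCc1ccc(O)c(-c2ccc3OC(CI)Cc3c2)c1 | intermediate
3 | (+)-β-eudesmol, 2-[(2R,4aR,8aS)-4a-methyl-8-methylidenedecahydronaphthalen-2-yl]propan-2-ol | C=C1CCC[C@]2(C)CC[C@@H](C(C)(C)O)C[C@H]21 | starting material
4 | eudesman-4-yl tertiary radical carrying the C11 carbinol (not isolated) | C[C]1CCC[C@]2(C)CC[C@@H](C(C)(C)O)C[C@H]21 | intermediate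
5 | eudesman-4-yl tertiary cation or its tetravalent alkylcobalt equivalent (not isolated) | C[C+]1CCC[C@]2(C)CC[C@@H](C(C)(C)O)C[C@H]21 | intermediate
6 | 2-[(2R,4aR,8R,8aR)-8-({2-[2-(iodomethyl)-2,3-dihydro-1-benzofuran-5-yl]-4-(prop-2-enyl)phenyl}oxy)-4a,8-dimethyldecahydronaphthalen-2-yl]propan-2-ol, 1:1 epimers at the dihydrobenzofuran carbon | C=CCc1ccc(O[C@]2(C)CCC[C@]3(C)CC[C@@H](C(C)(C)O)C[C@H]32)c(-c2ccc3OC(CI)Cc3c2)c1 | intermediate
7 | alkylzinc iodide formed from 6 by zinc insertion into the C–I bond (not isolated) | C=CCc1ccc(O[C@]2(C)CCC[C@]3(C)CC[C@@H](C(C)(C)O)C[C@H]32)c(-c2ccc3OC(C[Zn]I)Cc3c2)c1 | intermediate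
8 | 2-[(2R,4aR,8R,8aR)-8-{[4'-hydroxy-3',5-di(prop-2-enyl)biphenyl-2-yl]oxy}-4a,8-dimethyldecahydronaphthalen-2-yl]propan-2-ol | C=CCc1ccc(O[C@]2(C)CCC[C@]3(C)CC[C@@H](C(C)(C)O)C[C@H]32)c(-c2ccc(O)c(CC=C)c2)c1 | target

**Step count and risks**
Total step count: 3. Longest linear sequence: 3 (from honokiol 1; β-eudesmol 3 enters at step 2).

Most likely to fail, first: step 2, the proposed new reaction. The likely leaks are alkene isomerisation of 3 to the tetrasubstituted γ-isomer, slow capture of 5 by a hindered phenol used at one equivalent, ring C-alkylation, and some hydrogen-atom transfer to the allyl group. The fallback uses known chemistry: it sets out from 2 and 3 and comes back at 6. It is the Brønsted-acid-catalysed kinetic Markovnikov addition of a phenol to a 1,1-disubstituted alkene, the protocol used to make tert-butyl aryl ethers from isobutene (TfOH 5–10 mol %, CH2Cl2, −60 to −40 °C, 3 in twofold excess, cold Et3N quench). Acid protonates only the 1,1-disubstituted alkene, the same cation 5 is taken from the α face, and low temperature keeps O-alkylation ahead of ring alkylation. The free C11 carbinol is the weak point and limits the temperature. New compounds on this way: none F0.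

Second: step 1. Ring iodination of the electron-rich phenols or iodine uptake by the ring A allyl group could erode the masking. The fallback sets out from 3 and comes back at 8, with the two oxygens told apart by construction instead of by masking:
- 4-Allylphenol is ortho-brominated (NBS, iPr2NH 10 mol %, CH2Cl2, 0 °C) to 2-bromo-4-(prop-2-enyl)phenol F1.
- F1 is joined to 3 under the step 2 conditions (or the acid protocol above) to give 2-[(2R,4aR,8R,8aR)-8-[2-bromo-4-(prop-2-enyl)phenoxy]-4a,8-dimethyldecahydronaphthalen-2-yl]propan-2-ol F2.
- Suzuki–Miyaura coupling of F2 with 4-(prop-2-enyloxy)phenylboronic acid (Pd(OAc)2, SPhos, K3PO4, toluene/H2O, 80 °C) gives 2-[(2R,4aR,8R,8aR)-4a,8-dimethyl-8-{[5-(prop-2-enyl)-4'-(prop-2-enyloxy)biphenyl-2-yl]oxy}decahydronaphthalen-2-yl]propan-2-ol F3. No free phenol is present, so zerovalent palladium has no acceptor for allyl transfer.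
- Thermal aromatic Claisen rearrangement of F3 (N,N-diethylaniline, 190 °C) moves the O-allyl group to either of the two equivalent ortho positions and frees the 4'-OH, giving 8.

Third: step 3. Zinc insertion could be sluggish, or the alkylzinc 7 could be protonated to a 2-methyldihydrobenzofuran instead of fragmenting. The fallback sets out from 1 and comes back at 8, replacing the iodoether mask by a fluoride-labile silyl mask:
- Honokiol is monosilylated (TBDPSCl 1.0 equiv, imidazole, DMF, −20 °C) to 2-{4-[tert-butyl(diphenyl)silyl]oxy-3-(prop-2-enyl)phenyl}-4-(prop-2-enyl)phenol F4. The 4'-OH is expected to react first because it is slightly more acidic and less hindered; this is unverified, so the regiochemistry is checked by NOE and the 2-O-silyl isomer is removed by chromatography.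
- F4 and 3 under the step 2 conditions give the 4'-O-tert-butyldiphenylsilyl ether of the target F5. The silylated oxygen cannot cyclise onto its allyl group.
- TBAF in THF at 0 °C releases 8.

**Further compounds**
F0 | step 2 | none | none
F1 | step 1 | 2-bromo-4-(prop-2-enyl)phenol | C=CCc1ccc(O)c(Br)c1
F2 | step 1 | 2-[(2R,4aR,8R,8aR)-8-[2-bromo-4-(prop-2-enyl)phenoxy]-4a,8-dimethyldecahydronaphthalen-2-yl]propan-2-ol | C=CCc1ccc(O[C@]2(C)CCC[C@]3(C)CC[C@@H](C(C)(C)O)C[C@H]32)c(Br)c1
F3 | step 1 | 2-[(2R,4aR,8R,8aR)-4a,8-dimethyl-8-{[5-(prop-2-enyl)-4'-(prop-2-enyloxy)biphenyl-2-yl]oxy}decahydronaphthalen-2-yl]propan-2-ol | C=CCc1ccc(O[C@]2(C)CCC[C@]3(C)CC[C@@H](C(C)(C)O)C[C@H]32)c(-c2ccc(OCC=C)cc2)c1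
F4 | step 3 | 2-{4-[tert-butyl(diphenyl)silyl]oxy-3-(prop-2-enyl)phenyl}-4-(prop-2-enyl)phenol | C=CCc1ccc(O)c(-c2ccc(O[Si](c3ccccc3)(c3ccccc3)C(C)(C)C)c(CC=C)c2)c1
F5 | step 3 | 4'-O-tert-butyldiphenylsilyl ether of the target | C=CCc1ccc(O[C@]2(C)CCC[C@]3(C)CC[C@@H](C(C)(C)O)C[C@H]32)c(-c2ccc(O[Si](c3ccccc3)(c3ccccc3)C(C)(C)C)c(CC=C)c2)c1
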